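**Retrosynthetic overview**
- The target is reached by removing three aryl methyl ethers with thiolate (no acid) from its tri-O-methyl ether.
- That ether comes from an acyclic (E,E)-farnesyl trimethoxybenzaldehyde by one catalyst-controlled, proton-initiated polyene bicyclisation. Rings A and B close together, and C5, C10, C9 and the Δ7 alkene are set in this step.
- The aromatic ring is carried in complete, so the ring order is: arene (purchased), then rings A and B in a single operation.
- The farnesyl benzaldehyde comes from ring lithiation/formylation of the farnesyl arene, which comes from 1-bromo-2,4,5-trimethoxybenzene and (E,E)-farnesyl bromide.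

Target configuration (drimane numbering): 5S,9S,10S, i.e. trans-decalin with H-5 α, CH3-10 β and CH2Ar-9 β; this equals (1S,4aS,8aS) in octahydronaphthalene numbering.

Assumption: the IDPi acid in step 3 is the enantiomer that delivers the (5S,9S,10S) series; the sense of induction is to be established on the first run.

**Step 1**
Reactants: 1 1-bromo-2,4,5-trimethoxybenzene; 2 (2E,6E)-farnesyl bromide
Product: 4 1-[(2E,6E)-farnesyl]-2,4,5-trimethoxybenzene, via aryllithium 3 (not isolated)
Conditions: n-BuLi, THF, −78 °C; then CuBr·SMe2 (10 mol %), 2, −78 °C → rt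
Reagents that add atoms: none
Why: Bromine–lithium exchange gives the aryllithium, which under copper catalysis displaces the primary allylic bromide at the α-carbon (cuprate-type SN2 allylic substitution) with both E double bonds retained; no stereocentre is formed.

**Step 2**
Reactants: 4 1-[(2E,6E)-farnesyl]-2,4,5-trimethoxybenzene
Product: 7 5-[(2E,6E)-farnesyl]-2,3,6-trimethoxybenzaldehyde, via ring-lithiated arene 5 (not isolated), via hemiaminal alkoxide 6 (not isolated)
Conditions: n-BuLi (1.3 equiv), Et2O, 0 °C → rt; DMF, −78 °C → rt; then H2O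
Reagents that add atoms: N,N-dimethylformamide, CN(C)C=O
Why: Directed ortho-metalation, in which n-BuLi pre-coordinated by the two flanking methoxy groups removes the ring hydrogen between them (complex-induced proximity effect) faster, in ether without a diamine, than the benzylic/allylic CH2, followed by formylation of the aryllithium with DMF through the stable hemiaminal alkoxide; no stereocentre is formed.

**Step 3**
Reactants: 7 5-[(2E,6E)-farnesyl]-2,3,6-trimethoxybenzaldehyde
Product: 9 (5S,9S,10S)-11-(3-formyl-2,4,5-trimethoxyphenyl)drim-7-ene, via drimanyl C8 cation 8 (not isolated)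
Conditions: chiral IDPi Brønsted acid (N-triflyl imidodiphosphorimidate, 5 mol %, the enantiomer that gives (5S,9S,10S)-9), (CF3)3COH/CH2Cl2, −40 °C
Reagents that add atoms: none
Why: Proposed new method: the confined, strongly acidic chiral IDPi acid protonates one face of the terminal trisubstituted alkene, the (E,E)-triene folds chair–chair and closes rings A and B by anti additions (Stork–Eschenmoser cationic polyene cyclisation) so that H-5, CH3-10 and H-9 come out mutually trans/anti as in natural drimanes with the absolute sense fixed by the catalyst, the catalyst anion then removes the axial H-7 of the C8 cation to give the Δ7 alkene, and the formyl group (para to the only free ring position and hydrogen-bonded to the acid) switches off Friedel–Crafts capture of that cation while the methyl ethers prevent chroman formation; the closest known reactions are the IDPi-catalysed asymmetric bicyclisation of homofarnesol to ambrox and the superacid cyclisation of farnesyl arenes to drim-7-enes.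

**Step 4**
Reactants: 9 (5S,9S,10S)-11-(3-formyl-2,4,5-trimethoxyphenyl)drim-7-ene
Product: 11 2,3,6-trihydroxy-5-[(5S,9S,10S)-drim-7-en-11-yl]benzaldehyde (target), via trisodium triphenoxide 10 (not isolated)
Conditions: NaSEt (12 equiv), degassed DMF, 140 °C, Ar; then cold 1 M HCl, Na2S2O4 wash
Reagents that add atoms: none
Why: Nucleophilic O-demethylation (SN2 at methyl by ethanethiolate in a dipolar aprotic solvent), the two ethers ortho to the formyl group going first and the third under forcing, strictly non-acidic conditions that leave the Δ7 alkene, the aldehyde and the three stereocentres untouched, whereas acidic demethylation would close the phenol ortho to the benzylic carbon onto C8.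

**Compound list**
1 | 1-bromo-2,4,5-trimethoxybenzene | COc1cc(OC)c(OC)cc1Br | starting material
2 | (2E,6E)-farnesyl bromide, (2E,6E)-1-bromo-3,7,11-trimethyldodeca-2,6,10-triene | BrC/C=C(\C)CC/C=C(\C)CCC=C(C)C | starting material
3 | (2,4,5-trimethoxyphenyl)lithium | [Li]c1cc(OC)c(OC)cc1OC | intermediate
4 | 1-[(2E,6E)-farnesyl]-2,4,5-trimethoxybenzene | COc1cc(OC)c(OC)cc1C/C=C(\C)CC/C=C(\C)CCC=C(C)C | intermediate
5 | {5-[(2E,6E)-farnesyl]-2,3,6-trimethoxyphenyl}lithium | [Li]c1c(OC)c(OC)cc(C/C=C(\C)CC/C=C(\C)CCC=C(C)C)c1OC | intermediate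
6 | lithium (dimethylamino){5-[(2E,6E)-farnesyl]-2,3,6-trimethoxyphenyl}methanolate | [Li]OC(N(C)C)c1c(OC)c(OC)cc(C/C=C(\C)CC/C=C(\C)CCC=C(C)C)c1OC | intermediate
7 | 5-[(2E,6E)-farnesyl]-2,3,6-trimethoxybenzaldehyde | O=Cc1c(OC)c(OC)cc(C/C=C(\C)CC/C=C(\C)CCC=C(C)C)c1OC | intermediate
8 | (5S,9S,10R)-11-(3-formyl-2,4,5-trimethoxyphenyl)driman-8-yl cation, ion pair with the catalyst anion | C[C+]1CC[C@H]2C(C)(C)CCC[C@]2(C)[C@H]1Cc1cc(OC)c(OC)c(C=O)c1OC | intermediate
9 | 2,3,6-trimethoxy-5-{[(1S,4aS,8aS)-2,5,5,8a-tetramethyl-1,4,4a,5,6,7,8,8a-octahydronaphthalen-1-yl]methyl}benzaldehyde | CC1=CC[C@H]2C(C)(C)CCC[C@]2(C)[C@H]1Cc1cc(OC)c(OC)c(C=O)c1OC | intermediate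
10 | trisodium 3-formyl-5-{[(1S,4aS,8aS)-2,5,5,8a-tetramethyl-1,4,4a,5,6,7,8,8a-octahydronaphthalen-1-yl]methyl}benzene-1,2,4-triolate | CC1=CC[C@H]2C(C)(C)CCC[C@]2(C)[C@H]1Cc1cc([O-])c([O-])c(C=O)c1[O-].[Na+].[Na+].[Na+] | intermediate
11 | 2,3,6-trihydroxy-5-{[(1S,4aS,8aS)-2,5,5,8a-tetramethyl-1,4,4a,5,6,7,8,8a-octahydronaphthalen-1-yl]methyl}benzaldehyde | CC1=CC[C@H]2C(C)(C)CCC[C@]2(C)[C@H]1Cc1cc(O)c(O)c(C=O)c1O | target

**Totals**
Total step count: 4. Longest linear sequence: 4 steps (1 → 4 → 7 → 9 → 11).

**Three steps most likely to fail**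

Step 3 (key bicyclisation). The risks are low enantioselectivity with the bulky aryl group, incomplete cascade, and Δ8(12)/Δ8(9) alkene isomers (separable on AgNO3-impregnated silica). The fallback sets out from 7 and comes back at 9. Compound 7 is cyclised with an achiral superacid (ClSO3H, 2-nitropropane, −78 °C, Et3N quench); protonation of the formyl and methoxy oxygens deactivates the arene, and drim-7-enes are the usual main products. This gives the racemate, that is 9 together with its mirror image ent-9 F1. The enantiomers are separated by preparative SFC on a chiral amylose carbamate phase, and 9 goes on to step 4.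

Step 4 (triple demethylation). The risks are that the third, non-activated methyl ether survives and that the triphenoxide is air-oxidised. The fallback sets out from 9 and comes back at 11. Milder thiolate treatment (NaSEt, DMF, 90 °C, then cold dilute HCl) removes only the two methyl groups ortho to the formyl group and gives the bis-phenol 2,6-dihydroxy-3-methoxy-5-(drim-7-en-11-yl)benzaldehyde F2. Its p-methoxyphenol unit is oxidised with PhI(OAc)2 in MeCN/H2O at 0 °C to the hydroxy-p-quinone F3 with loss of methanol. Reduction with Na2S2O4 in THF/H2O then gives 11.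

Step 2 (ring lithiation of the polyene). The risk is competing deprotonation of the benzylic/allylic CH2. The fallback sets out from 2 and comes back at 7; the formyl group is installed before the polyene is attached, at the cost of two extra steps.
- Purchased 1,2,4-trimethoxybenzene F4 is lithiated between its 2- and 4-methoxy groups (n-BuLi, TMEDA, THF, 0 °C) to (2,3,6-trimethoxyphenyl)lithium F5.
- Quenching with DMF gives the hemiaminal alkoxide F6, which gives 2,3,6-trimethoxybenzaldehyde F7 on aqueous work-up.
- NBS in MeCN brominates para to the 2-methoxy group to give 5-bromo-2,3,6-trimethoxybenzaldehyde F8.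
- Miyaura borylation (B2pin2, PdCl2(dppf), KOAc, dioxane, 90 °C) gives the pinacol boronate F9.
- Suzuki–Miyaura allyl–aryl coupling of F9 with 2 (Pd(PPh3)4, K2CO3, THF/H2O, 60 °C) gives 7 with the linear (E,E) chain.

**Further compounds**
F1 | step 3 | ent-9, 2,3,6-trimethoxy-5-{[(1R,4aR,8aR)-2,5,5,8a-tetramethyl-1,4,4a,5,6,7,8,8a-octahydronaphthalen-1-yl]methyl}benzaldehyde | CC1=CC[C@@H]2C(C)(C)CCC[C@@]2(C)[C@@H]1Cc1cc(OC)c(OC)c(C=O)c1OC
F2 | step 4 | 2,6-dihydroxy-3-methoxy-5-{[(1S,4aS,8aS)-2,5,5,8a-tetramethyl-1,4,4a,5,6,7,8,8a-octahydronaphthalen-1-yl]methyl}benzaldehyde | CC1=CC[C@H]2C(C)(C)CCC[C@]2(C)[C@H]1Cc1cc(OC)c(O)c(C=O)c1O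
F3 | step 4 | 2-hydroxy-3,6-dioxo-5-{[(1S,4aS,8aS)-2,5,5,8a-tetramethyl-1,4,4a,5,6,7,8,8a-octahydronaphthalen-1-yl]methyl}cyclohexa-1,4-diene-1-carbaldehyde | CC1=CC[C@H]2C(C)(C)CCC[C@]2(C)[C@H]1CC1=CC(=O)C(O)=C(C=O)C1=O
F4 | step 2 | 1,2,4-trimethoxybenzene (purchased) | COc1ccc(OC)c(OC)c1
F5 | step 2 | (2,3,6-trimethoxyphenyl)lithium | [Li]c1c(OC)ccc(OC)c1OC
F6 | step 2 | lithium (dimethylamino)(2,3,6-trimethoxyphenyl)methanolate | [Li]OC(N(C)C)c1c(OC)ccc(OC)c1OC
F7 | step 2 | 2,3,6-trimethoxybenzaldehyde | O=Cc1c(OC)ccc(OC)c1OC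
F8 | step 2 | 5-bromo-2,3,6-trimethoxybenzaldehyde | O=Cc1c(OC)c(OC)cc(Br)c1OC
F9 | step 2 | 2,3,6-trimethoxy-5-(4,4,5,5-tetramethyl-1,3,2-dioxaborolan-2-yl)benzaldehyde | O=Cc1c(OC)c(OC)cc(B2OC(C)(C)C(C)(C)O2)c1OC
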